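**Retrosynthetic overview**

- The target is a (2S)-5,7-dihydroxyflavanone whose ring B (3,5-dimethoxy-4-oxyphenyl) carries an erythro (αR,βS) guaiacylglycerol β-ether; the last two steps only unmask hydroxyl groups (acetal hydrolysis, hydrogenolysis of three benzyl ethers).
- Key disconnection: ring C is cut at O1–C8a and at C4–C4a, giving 3,5-bis(benzyloxy)benzyne (ring A) and an open-chain (S)-β-hydroxynitrile. In the forward sense the alkoxide adds to the aryne and the C4a carbanion closes ring C on the nitrile carbon C4, so the ring-closing bond is C4–C4a.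
- Enabling feature: ring A is a 1,3,5-trioxygenated benzene in which C4a lies between C8a–O1 and C5–O. In the aryne C8a≡C4a the C5 oxygen steers the O-nucleophile to C8a and holds the charge at C4a, and C4 is 1,3 to O1 across the saturated C2–C3 unit, so the acylation is a six-membered closure.
- C2 (S) comes from asymmetric transfer hydrogenation of a β-ketonitrile made from a methyl benzoate and lithioacetonitrile; Cα/Cβ come from an Evans syn glycolate aldol (threo) followed by Mitsunobu inversion at Cα (erythro).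
- Order of rings: rings A, B and D are bought as benzenes, a temporary 1,3-dioxane protects the diol, and ring C is the only ring of the target that is built, in the key step.

Key step: step 12

Remark (assumption on the chemistry): the chloroacetyl imide used in step 1 is taken as a purchasable building block (otherwise one N-acylation of (R)-4-benzyloxazolidin-2-one with chloroacetyl chloride). Flavanone atoms are numbered O1, C2–C8a; the glycerol carbons are Cα (benzylic carbinol), Cβ (aryloxy carbon) and Cγ (CH2OH).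

**Route**

Step 1
Reactants: 1 methyl 4-hydroxy-3,5-dimethoxybenzoate (methyl syringate); 2 (R)-4-benzyl-3-(chloroacetyl)oxazolidin-2-one
Product: 3 (R)-4-benzyl-3-{2-[2,6-dimethoxy-4-(methoxycarbonyl)phenoxy]acetyl}oxazolidin-2-one
Conditions: K2CO3, NaI (cat.), MeCN, 50 °C
Reagents that add atoms: none
Why: Williamson etherification, an SN2 displacement at the α-halo carbonyl carbon (iodide catalysis) that should be much faster than attack of the hindered 2,6-dimethoxyphenoxide at the imide carbonyls.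

Step 2
Reactants: 3 (R)-4-benzyl-3-{2-[2,6-dimethoxy-4-(methoxycarbonyl)phenoxy]acetyl}oxazolidin-2-one; 4 4-(benzyloxy)-3-methoxybenzaldehyde
Product: 7 (R)-4-benzyl-3-[(2R,3S)-3-(4-benzyloxy-3-methoxyphenyl)-2-(2,6-dimethoxy-4-methoxycarbonylphenoxy)-3-hydroxypropanoyl]oxazolidin-2-one (syn aldol adduct), via boron enolate 5 (not isolated), via boron aldolate 6 (not isolated)
Conditions: Bu2BOTf, i-Pr2NEt, CH2Cl2, 0 °C; then 4, −78 → 0 °C; then pH 7 buffer, MeOH, H2O2, 0 °C
Reagents that add atoms: none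
Why: Evans boron-mediated syn glycolate aldol reaction, in which the (Z)-enolate 5 reacts through a Zimmerman–Traxler chair on the face opposite the benzyl group of the (R)-auxiliary, which sets the (2R,3S) imide, i.e. the threo (αS,βS) arrangement, as established for aryloxyacetyl oxazolidinones.

Step 3
Reactants: 7 syn aldol adduct
Product: 8 methyl 4-{[(1S,2S)-1-(4-benzyloxy-3-methoxyphenyl)-1,3-dihydroxypropan-2-yl]oxy}-3,5-dimethoxybenzoate (threo diol)
Conditions: NaBH4, THF/H2O, 0 °C → rt
Reagents that add atoms: none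
Why: Reductive removal of the Evans auxiliary, in which NaBH4 reduces the activated exocyclic imide carbonyl to the primary alcohol while the methyl benzoate is inert and no stereocentre is touched.

Step 4
Reactants: 8 threo diol
Product: 9 methyl 4-{[(1R,2S)-1-(4-benzyloxy-3-methoxyphenyl)-1,3-bis(4-nitrobenzoyloxy)propan-2-yl]oxy}-3,5-dimethoxybenzoate
Conditions: 4-nitrobenzoic acid, PPh3, DIAD (3 equiv each), THF, 0 °C → rt
Reagents that add atoms: 4-nitrobenzoic acid (O=C(O)c1ccc(cc1)[N+](=O)[O-])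
Why: Mitsunobu esterification, in which the primary alcohol is esterified and the benzylic alkoxyphosphonium ion is displaced by the carboxylate in an SN2 step with inversion, turning Cα from S to R (threo to erythro) while Cβ is not involved.

Step 5
Reactants: 9 bis(4-nitrobenzoate)
Product: 10 methyl 4-{[(1R,2S)-1-(4-benzyloxy-3-methoxyphenyl)-1,3-dihydroxypropan-2-yl]oxy}-3,5-dimethoxybenzoate (erythro diol)
Conditions: K2CO3 (cat.), MeOH/THF, 0 °C → rt
Reagents that add atoms: none
Why: Base-catalysed transesterification (Zemplén-type methanolysis) cleaves both electron-poor aryl esters at the acyl carbon, so Cα keeps its new configuration.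

Step 6
Reactants: 10 erythro diol
Product: 11 methyl 4-{[(4R,5S)-4-(4-benzyloxy-3-methoxyphenyl)-2,2-dimethyl-1,3-dioxan-5-yl]oxy}-3,5-dimethoxybenzoate
Conditions: Me2C(OMe)2, PPTS (cat.), CH2Cl2, rt
Reagents that add atoms: 2,2-dimethoxypropane (COC(C)(C)OC)
Why: Acid-catalysed transacetalisation of the 1,3-diol gives the isopropylidene acetal, which is inert to the organolithium, fluoride and alkoxide conditions that follow.

Step 7
Reactants: 11 acetonide ester
Product: 12 3-(4-{[(4R,5S)-4-(4-benzyloxy-3-methoxyphenyl)-2,2-dimethyl-1,3-dioxan-5-yl]oxy}-3,5-dimethoxyphenyl)-3-oxopropanenitrile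
Conditions: MeCN, n-BuLi, THF, −78 °C; then 11, −78 → −40 °C; then aq. NH4Cl
Reagents that add atoms: acetonitrile (CC#N)
Why: Claisen-type acylation of lithioacetonitrile by the methyl ester, which stops at the ketone because the β-ketonitrile is deprotonated as it forms (hence the excess of base).

Step 8
Reactants: 12 β-ketonitrile
Product: 13 (3S)-3-(4-{[(4R,5S)-4-(4-benzyloxy-3-methoxyphenyl)-2,2-dimethyl-1,3-dioxan-5-yl]oxy}-3,5-dimethoxyphenyl)-3-hydroxypropanenitrile
Conditions: RuCl[(S,S)-TsDPEN](p-cymene) (1 mol%), HCO2H/Et3N (5:2), EtOAc, 30 °C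
Reagents that add atoms: none
Why: Noyori–Ikariya asymmetric transfer hydrogenation of an aryl ketone, in which the (S,S)-ligand should deliver hydride to the face that gives the (S)-carbinol, as known for aroylacetonitriles, under catalyst control with no influence from the remote stereocentres.

Step 9
Reactants: 14 3,5-bis(benzyloxy)phenol
Product: 15 3,5-bis(benzyloxy)phenyl N-isopropylcarbamate
Conditions: i-PrNCO, Et3N (cat.), CH2Cl2, rt
Reagents that add atoms: isopropyl isocyanate (CC(C)N=C=O)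
Why: Base-catalysed addition of the phenol to the isocyanate installs a directing group that can later be removed with mild base.

Step 10
Reactants: 15 3,5-bis(benzyloxy)phenyl N-isopropylcarbamate
Product: 18 3,5-bis(benzyloxy)-2-(trimethylsilyl)phenyl N-isopropylcarbamate, via N-silyl carbamate 16 (not isolated), via N-silyl C-silyl carbamate 17 (not isolated)
Conditions: TBSOTf, TMEDA, Et2O, 0 °C → rt; then n-BuLi, TMEDA, −78 °C; then TMSCl, −78 °C → rt; then aq. NaHSO4
Reagents that add atoms: chlorotrimethylsilane (C[Si](C)(C)Cl)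
Why: Directed ortho-metalation, in which the N-silylated carbamate and the neighbouring benzyloxy group direct lithiation cooperatively to the carbon between them, which is silylated, and the N-silyl group is lost in the acidic work-up.

Step 11
Reactants: 18 3,5-bis(benzyloxy)-2-(trimethylsilyl)phenyl N-isopropylcarbamate
Product: 20 3,5-bis(benzyloxy)-2-(trimethylsilyl)phenyl trifluoromethanesulfonate, via silylphenol 19 (not isolated)
Conditions: DBU, Et2NH, MeCN, 40 °C; then PhNTf2, rt
Reagents that add atoms: N-phenylbis(trifluoromethanesulfonimide) (O=S(=O)(N(c1ccccc1)S(=O)(=O)C(F)(F)F)C(F)(F)F)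
Why: E1cB cleavage of the N-monosubstituted carbamate (the isocyanate is trapped by diethylamine) frees the phenoxide, which is triflated in the same flask to give the 2-silylaryl triflate aryne precursor.

Step 12
Reactants: 13 (3S)-hydroxynitrile; 20 3,5-bis(benzyloxy)-2-(trimethylsilyl)phenyl trifluoromethanesulfonate
Product: 23 (2S)-5,7-bis(benzyloxy)-2-(4-{[(4R,5S)-4-(4-benzyloxy-3-methoxyphenyl)-2,2-dimethyl-1,3-dioxan-5-yl]oxy}-3,5-dimethoxyphenyl)chroman-4-one, via aryne 21 (not isolated), via ketimine 22 (not isolated)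
Conditions: NaH, THF, 0 °C; then 20 (slow addition), KF, 18-crown-6, THF, 0 °C → rt; then AcOH/NaOAc buffer (pH 5), THF/H2O, 40 °C
Reagents that add atoms: water (O)
Why: Proposed new method: the sodium alkoxide of 13 adds to aryne 21 at the aryne carbon meta to the neighbouring benzyloxy group (future C8a), as the aryne distortion model predicts for 3-alkoxyarynes, which forms the O1–C8a bond and leaves the carbanion at C4a; this carbanion attacks the nitrile carbon C4 in a 6-exo-dig closure of ring C (the C4–C4a bond) to give the N-metalated ketimine, which is protonated to 22 and hydrolysed to ketone 23 only in the buffered work-up. The closest known reaction types are the fluoride-induced annulations of arynes with salicylates and with 2-aminobenzonitriles (heteroatom adds, then the aryl anion closes a six-membered ring on the ester or nitrile), the O-arylation of alcohols by arynes and the acyl-alkylation of 3,5-dialkoxybenzynes; new is an aliphatic β-alkoxide combined with a nitrile trap on a saturated tether. No stereocentre is formed: C2 keeps the S configuration of step 8 because its C–O bond is never broken. The step needs regioselectivity (O at C8a, C at C4a), which the C5 alkoxy group of the aryne secures, and it needs ring closure to outrun protonation of the carbanion, which is favoured by the absence of O–H after deprotonation, by THF as solvent and by the six-membered transition state. A nitrile is used instead of an ester because the closed product then stays at the ketimine level in the basic medium, where the C3 hydrogens are much less acidic than in the flavanone, so the base-induced opening of ring C to a chalcone, which would racemise C2, should be avoided.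

Step 13
Reactants: 23 flavanone acetonide
Product: 24 (2S)-5,7-bis(benzyloxy)-2-(4-{[(1R,2S)-1-(4-benzyloxy-3-methoxyphenyl)-1,3-dihydroxypropan-2-yl]oxy}-3,5-dimethoxyphenyl)chroman-4-one
Conditions: AcOH/H2O/THF (3:1:1), 40 °C
Reagents that add atoms: none
Why: Mild acid-catalysed acetal hydrolysis, under which flavanones are configurationally stable and the benzylic Cα–O bond, still para to a benzyl ether and not to a free phenol, should not ionise.

Step 14
Reactants: 24 tri-O-benzyl flavanone diol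
Product: 25 (2S)-5,7-dihydroxy-2-(4-{[(1R,2S)-1,3-dihydroxy-1-(4-hydroxy-3-methoxyphenyl)propan-2-yl]oxy}-3,5-dimethoxyphenyl)chroman-4-one (target)
Conditions: H2 (1 atm), Pd/C (10 wt%), EtOAc/MeOH, rt
Reagents that add atoms: none
Why: Heterogeneous catalytic hydrogenolysis of the three aryl benzyl ethers under neutral conditions, where O-benzyl cleavage should be much faster than hydrogenolysis of the C2–O1 and Cα–OH bonds or reduction of the aryl ketone, as is routine for benzyl-protected flavanones and arylglycerol β-aryl ethers.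

**Compound list**

1 | methyl 4-hydroxy-3,5-dimethoxybenzoate | COC(=O)c1cc(OC)c(O)c(OC)c1 | starting material
2 | (R)-4-benzyl-3-(chloroacetyl)oxazolidin-2-one | ClCC(=O)N1[C@H](Cc2ccccc2)COC1=O | starting material
3 | (R)-4-benzyl-3-{2-[2,6-dimethoxy-4-(methoxycarbonyl)phenoxy]acetyl}oxazolidin-2-one | COC(=O)c1cc(OC)c(OCC(=O)N2[C@H](Cc3ccccc3)COC2=O)c(OC)c1 | intermediate
4 | 4-(benzyloxy)-3-methoxybenzaldehyde | COc1cc(C=O)ccc1OCc1ccccc1 | starting material
5 | dibutylboron (Z)-enolate of 3 (not isolated) | CCCCB(CCCC)O/C(N1[C@H](Cc2ccccc2)COC1=O)=C\Oc1c(OC)cc(C(=O)OC)cc1OC | intermediate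
6 | O-dibutylboryl aldolate of 7 (not isolated) | COc1cc([C@H](OB(CCCC)CCCC)[C@H](C(=O)N3[C@H](Cc4ccccc4)COC3=O)Oc2c(OC)cc(C(=O)OC)cc2OC)ccc1OCc1ccccc1 | intermediate
7 | (R)-4-benzyl-3-[(2R,3S)-3-(4-benzyloxy-3-methoxyphenyl)-2-(2,6-dimethoxy-4-methoxycarbonylphenoxy)-3-hydroxypropanoyl]oxazolidin-2-one | COc1cc([C@H](O)[C@H](C(=O)N3[C@H](Cc4ccccc4)COC3=O)Oc2c(OC)cc(C(=O)OC)cc2OC)ccc1OCc1ccccc1 | intermediate
8 | methyl 4-{[(1S,2S)-1-(4-benzyloxy-3-methoxyphenyl)-1,3-dihydroxypropan-2-yl]oxy}-3,5-dimethoxybenzoate | COc1cc([C@H](O)[C@H](CO)Oc2c(OC)cc(C(=O)OC)cc2OC)ccc1OCc1ccccc1 | intermediate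
9 | methyl 4-{[(1R,2S)-1-(4-benzyloxy-3-methoxyphenyl)-1,3-bis(4-nitrobenzoyloxy)propan-2-yl]oxy}-3,5-dimethoxybenzoate | COc1cc([C@@H](OC(=O)c3ccc(cc3)[N+](=O)[O-])[C@H](COC(=O)c3ccc(cc3)[N+](=O)[O-])Oc2c(OC)cc(C(=O)OC)cc2OC)ccc1OCc1ccccc1 | intermediate
10 | methyl 4-{[(1R,2S)-1-(4-benzyloxy-3-methoxyphenyl)-1,3-dihydroxypropan-2-yl]oxy}-3,5-dimethoxybenzoate | COc1cc([C@@H](O)[C@H](CO)Oc2c(OC)cc(C(=O)OC)cc2OC)ccc1OCc1ccccc1 | intermediate
11 | methyl 4-{[(4R,5S)-4-(4-benzyloxy-3-methoxyphenyl)-2,2-dimethyl-1,3-dioxan-5-yl]oxy}-3,5-dimethoxybenzoate | COc1cc([C@H]3OC(C)(C)OC[C@@H]3Oc2c(OC)cc(C(=O)OC)cc2OC)ccc1OCc1ccccc1 | intermediate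
12 | 3-(4-{[(4R,5S)-4-(4-benzyloxy-3-methoxyphenyl)-2,2-dimethyl-1,3-dioxan-5-yl]oxy}-3,5-dimethoxyphenyl)-3-oxopropanenitrile | COc1cc([C@H]3OC(C)(C)OC[C@@H]3Oc2c(OC)cc(C(=O)CC#N)cc2OC)ccc1OCc1ccccc1 | intermediate
13 | (3S)-3-(4-{[(4R,5S)-4-(4-benzyloxy-3-methoxyphenyl)-2,2-dimethyl-1,3-dioxan-5-yl]oxy}-3,5-dimethoxyphenyl)-3-hydroxypropanenitrile | COc1cc([C@H]3OC(C)(C)OC[C@@H]3Oc2c(OC)cc([C@@H](O)CC#N)cc2OC)ccc1OCc1ccccc1 | intermediate
14 | 3,5-bis(benzyloxy)phenol | Oc1cc(OCc2ccccc2)cc(OCc2ccccc2)c1 | starting material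
15 | 3,5-bis(benzyloxy)phenyl N-isopropylcarbamate | CC(C)NC(=O)Oc1cc(OCc2ccccc2)cc(OCc2ccccc2)c1 | intermediate
16 | 3,5-bis(benzyloxy)phenyl N-(tert-butyldimethylsilyl)-N-isopropylcarbamate (not isolated) | CC(C)N(C(=O)Oc1cc(OCc2ccccc2)cc(OCc2ccccc2)c1)[Si](C)(C)C(C)(C)C | intermediate
17 | 3,5-bis(benzyloxy)-2-(trimethylsilyl)phenyl N-(tert-butyldimethylsilyl)-N-isopropylcarbamate (not isolated) | CC(C)N(C(=O)Oc1cc(OCc2ccccc2)cc(OCc2ccccc2)c1[Si](C)(C)C)[Si](C)(C)C(C)(C)C | intermediate
18 | 3,5-bis(benzyloxy)-2-(trimethylsilyl)phenyl N-isopropylcarbamate | CC(C)NC(=O)Oc1cc(OCc2ccccc2)cc(OCc2ccccc2)c1[Si](C)(C)C | intermediate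
19 | 3,5-bis(benzyloxy)-2-(trimethylsilyl)phenol (not isolated) | Oc1cc(OCc2ccccc2)cc(OCc2ccccc2)c1[Si](C)(C)C | intermediate
20 | 3,5-bis(benzyloxy)-2-(trimethylsilyl)phenyl trifluoromethanesulfonate | C[Si](C)(C)c1c(OS(=O)(=O)C(F)(F)F)cc(OCc2ccccc2)cc1OCc1ccccc1 | intermediate
21 | 3,5-bis(benzyloxy)benzyne (not isolated) | C1#CC(OCc2ccccc2)=CC(OCc2ccccc2)=C1 | intermediate
22 | (2S)-5,7-bis(benzyloxy)-2-(4-{[(4R,5S)-4-(4-benzyloxy-3-methoxyphenyl)-2,2-dimethyl-1,3-dioxan-5-yl]oxy}-3,5-dimethoxyphenyl)chroman-4-imine (not isolated) | COc1cc([C@H]3OC(C)(C)OC[C@@H]3Oc2c(OC)cc([C@@H]4CC(=N)c5c(OCc6ccccc6)cc(OCc6ccccc6)cc5O4)cc2OC)ccc1OCc1ccccc1 | intermediate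
23 | (2S)-5,7-bis(benzyloxy)-2-(4-{[(4R,5S)-4-(4-benzyloxy-3-methoxyphenyl)-2,2-dimethyl-1,3-dioxan-5-yl]oxy}-3,5-dimethoxyphenyl)chroman-4-one | COc1cc([C@H]3OC(C)(C)OC[C@@H]3Oc2c(OC)cc([C@@H]4CC(=O)c5c(OCc6ccccc6)cc(OCc6ccccc6)cc5O4)cc2OC)ccc1OCc1ccccc1 | intermediate
24 | (2S)-5,7-bis(benzyloxy)-2-(4-{[(1R,2S)-1-(4-benzyloxy-3-methoxyphenyl)-1,3-dihydroxypropan-2-yl]oxy}-3,5-dimethoxyphenyl)chroman-4-one | COc1cc([C@@H](O)[C@H](CO)Oc2c(OC)cc([C@@H]3CC(=O)c4c(OCc5ccccc5)cc(OCc5ccccc5)cc4O3)cc2OC)ccc1OCc1ccccc1 | intermediate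
25 | (2S)-5,7-dihydroxy-2-(4-{[(1R,2S)-1,3-dihydroxy-1-(4-hydroxy-3-methoxyphenyl)propan-2-yl]oxy}-3,5-dimethoxyphenyl)chroman-4-one | COc1cc([C@@H](O)[C@H](CO)Oc2c(OC)cc([C@@H]3CC(=O)c4c(O)cc(O)cc4O3)cc2OC)ccc1O | target

**Step count**

Total steps: 14. Longest linear sequence: 11 (steps 1–8 and 12–14); steps 9–11 make the aryne precursor.

**Steps most likely to fail**

Step 12 (Proposed new method). The aryl carbanion may be protonated before it closes on the nitrile, giving plain O-arylation. The alkoxide may attack the sulfonyl sulfur of the triflate instead of the aryne. Proton abstraction at C3 followed by β-elimination of the aryloxide would destroy the C2 stereocentre. The fallback closes the same C4–C4a bond by known chemistry and sets out from 12. The enantiomeric catalyst RuCl[(R,R)-TsDPEN](p-cymene) under the conditions of step 8 should give (3R)-3-(4-{[(4R,5S)-4-(4-benzyloxy-3-methoxyphenyl)-2,2-dimethyl-1,3-dioxan-5-yl]oxy}-3,5-dimethoxyphenyl)-3-hydroxypropanenitrile F1. Mitsunobu etherification (PPh3, DIAD, THF, 0 °C) with 2-bromo-3,5-bis(benzyloxy)phenol F2 (from 14 by ortho-bromination with N-bromosuccinimide, CH2Cl2, −78 °C) should give, with inversion, (3S)-3-[2-bromo-3,5-bis(benzyloxy)phenoxy]-3-(4-{[(4R,5S)-4-(4-benzyloxy-3-methoxyphenyl)-2,2-dimethyl-1,3-dioxan-5-yl]oxy}-3,5-dimethoxyphenyl)propanenitrile F3. Bromine–lithium exchange (t-BuLi, THF, −100 °C) and warming should bring about a Parham cyclisation of the aryllithium onto the nitrile; protonation gives ketimine 22, where the fallback comes back to the route, and 22 is hydrolysed to 23 as in step 12.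

Step 4. The electron-rich benzylic alkoxyphosphonium ion may ionise, so that inversion at Cα is incomplete, or it may eliminate towards the enol ether. The fallback replaces substitution by oxidation and reduction and sets out from 8. TBSCl/imidazole (CH2Cl2, 0 °C) should give methyl 4-{[(1S,2S)-1-(4-benzyloxy-3-methoxyphenyl)-3-(tert-butyldimethylsilyloxy)-1-hydroxypropan-2-yl]oxy}-3,5-dimethoxybenzoate F4. Dess–Martin periodinane should oxidise the benzylic alcohol to methyl 4-{[(2S)-1-(4-benzyloxy-3-methoxyphenyl)-3-(tert-butyldimethylsilyloxy)-1-oxopropan-2-yl]oxy}-3,5-dimethoxybenzoate F5 without touching Cβ. Chelation-controlled reduction with Zn(BH4)2 (Et2O, −30 °C), the mode that gives the anti (erythro) relationship for α-aryloxy ketones, should give methyl 4-{[(1R,2S)-1-(4-benzyloxy-3-methoxyphenyl)-3-(tert-butyldimethylsilyloxy)-1-hydroxypropan-2-yl]oxy}-3,5-dimethoxybenzoate F6. TBAF/AcOH (THF) then removes the silyl group, and the fallback comes back to the route at 10.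

Step 8. The largely enolised β-ketonitrile may turn over slowly or with eroded facial selectivity, and the acetal may suffer formolysis in the acidic medium. The fallback replaces catalytic transfer hydrogenation by a stoichiometric, reagent-controlled reduction: from 12, (−)-B-chlorodiisopinocampheylborane (THF, −25 °C; diethanolamine work-up), which gives (S)-carbinols from aryl alkyl ketones, leads directly back to the route at 13 without any new compound.

**Further compounds**

F1 | step 12 | (3R)-3-(4-{[(4R,5S)-4-(4-benzyloxy-3-methoxyphenyl)-2,2-dimethyl-1,3-dioxan-5-yl]oxy}-3,5-dimethoxyphenyl)-3-hydroxypropanenitrile | COc1cc([C@H]3OC(C)(C)OC[C@@H]3Oc2c(OC)cc([C@H](O)CC#N)cc2OC)ccc1OCc1ccccc1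
F2 | step 12 | 2-bromo-3,5-bis(benzyloxy)phenol | Oc1cc(OCc2ccccc2)cc(OCc2ccccc2)c1Br
F3 | step 12 | (3S)-3-[2-bromo-3,5-bis(benzyloxy)phenoxy]-3-(4-{[(4R,5S)-4-(4-benzyloxy-3-methoxyphenyl)-2,2-dimethyl-1,3-dioxan-5-yl]oxy}-3,5-dimethoxyphenyl)propanenitrile | COc1cc([C@H]3OC(C)(C)OC[C@@H]3Oc2c(OC)cc([C@@H](Oc4cc(OCc5ccccc5)cc(OCc5ccccc5)c4Br)CC#N)cc2OC)ccc1OCc1ccccc1
F4 | step 4 | methyl 4-{[(1S,2S)-1-(4-benzyloxy-3-methoxyphenyl)-3-(tert-butyldimethylsilyloxy)-1-hydroxypropan-2-yl]oxy}-3,5-dimethoxybenzoate | COc1cc([C@H](O)[C@H](CO[Si](C)(C)C(C)(C)C)Oc2c(OC)cc(C(=O)OC)cc2OC)ccc1OCc1ccccc1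
F5 | step 4 | methyl 4-{[(2S)-1-(4-benzyloxy-3-methoxyphenyl)-3-(tert-butyldimethylsilyloxy)-1-oxopropan-2-yl]oxy}-3,5-dimethoxybenzoate | COc1cc(C(=O)[C@H](CO[Si](C)(C)C(C)(C)C)Oc2c(OC)cc(C(=O)OC)cc2OC)ccc1OCc1ccccc1
F6 | step 4 | methyl 4-{[(1R,2S)-1-(4-benzyloxy-3-methoxyphenyl)-3-(tert-butyldimethylsilyloxy)-1-hydroxypropan-2-yl]oxy}-3,5-dimethoxybenzoate | COc1cc([C@@H](O)[C@H](CO[Si](C)(C)C(C)(C)C)Oc2c(OC)cc(C(=O)OC)cc2OC)ccc1OCc1ccccc1
F0 | step 8 | none | none
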